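The constants of this flask are hidden, so we read two stand-ins for them off the runs.

all flasks: coupling partner 600 mM; free catalyst 24.0 mM
- south: starting material 300 mM
- south-east: starting material 450 mM
- north-east: starting material 900 mM; time 87 h

- south run (time / h: [starting material] / mM): 6.6: 253.4; 20: 221.2; 38: 197.1; 61: 183.4; 87: 181.8
- south-east run (time / h: [starting material] / mM): 6.6: 397.5; 20: 352.4; 38: 313.9; 61: 290.1; 87: 274.9

(readings scatter by 2 mM)

- Overall: starting material + coupling partner -> target, with free catalyst as catalyst.
- Constant volume, constant temperature.
- "The second partner" is coupling partner.
- An order is taken over about fifteen percent of the charge, up and down.

* reaction order in [starting material] at the outset, round the charge of the south run, defined at two percent of the starting material turned into target (one fixed amount of target, the same in the runs compared)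
* starting material in the north-east run at 87 h, as a share of the starting material charged
* which of these the readings show (the product kills the catalyst / the second partner kills the catalyst / the by-product ties up the catalyst / two substrates go astray together / nothing beyond the main steps)

The south run reads as stopped: from 61 h to 87 h it drops 1.60 mM, within the scatter of 2 mM, with 181.8 mM of starting material still there, so we take its catalyst to be lost. That end gives the reach P, the natural logarithm of charge over what stays: 0.501. The south-east run has come to 0.493 at 87 h, but it still drops 15.2 mM from 61 h to 87 h, so its own end is unread. We assume P is the same for both, which amounts to assuming that the catalyst turns a share of the charge, not an amount. We also assume that the logarithm climbs towards P and that its gap to P shrinks by a factor e in each lifetime τ. The south run at 20 h gives 21.3 h, and the south-east run at 38 h gives 29.9 h, longer than in the south run.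

What must be known well for the north-east run? Catalyst and partner charges are the same in the south, south-east and north-east runs, so they drop out. One scatter of error in the south run's end moves the north-east share by 0.64 percentage points. The lifetime needs more care. Left at the south-east value, it gives a north-east share of 62.3%. Stretched in line with the charge, it becomes 55.7 h, our estimate of the lifetime τ of the north-east run, and we expect 67.3% of its starting material left. That shift of 5 points is larger than the error from P.

The forecast gives order 0.5, share 74% and "two substrates go astray together", reasoning that “The more concentrated run also loses rate faster early on.” Our share is lower than its share.

The flask gives order 0.36, share 68.4% and "the second partner kills the catalyst".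

    free catalyst + starting material → loaded catalyst + by-product (5.148 L mol⁻¹ h⁻¹)
    loaded catalyst + coupling partner → target + free catalyst (0.5328 L mol⁻¹ h⁻¹)
    free catalyst + coupling partner → spent catalyst + coupling partner (0.4320 L mol⁻¹ h⁻¹)

Free catalyst either takes up starting material or meets coupling partner, and that meeting makes spent catalyst while the partner comes through unchanged. At 87 h the north-east run has lived 1.56 lifetimes by our τ. The same count for the south-east run, whose own readings set its τ and so give no check, is 2.91, which gives 62.3% left, where its reading stands at 61.1%. With that loss taken away, the north-east run at 87 h holds 54.1% of its starting material against 68.4%, so the loss accounts for 14 points.

The earlier runs and the new flask come from a simulation with made-up constants; scatter was added.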